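(All runs are simulated with made-up constants, and the scatter is random.)

I read each new flask at 25 d, so I ask first where a flask ends and then whether 25 d gets it there.

| setting | beta | theta | delta | violet | ochre | amber | grey | blue |
|---|---|---|---|---|---|---|---|---|
| starting material | 0.031 M | 0.031 M | 0.046 M | 0.031 M | 0.031 M | 0.031 M | 0.031 M | 0.031 M |
| protic impurity | 4.2 mM | 9.3 mM | 6.2 mM | 6.20 mM | 6.20 mM | 6.20 mM | 6.20 mM | 6.20 mM |
| temperature | 15 °C | 55 °C | 15 °C | 50 °C | 35 °C | 90 °C | 80 °C | 20 °C |
| remark | run made earlier | run made earlier | run made earlier |  |  |  |  |  |
| time |  |  |  | 25 d | 25 d | 25 d | 25 d | 25 d |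

| run | time / d | product / % |
|---|---|---|
| beta | 8.00 | 0.1 |
| beta | 25.0 | 0 |
| beta | 50.0 | 0 |
| beta | 60.0 | 0.1 |
| beta | 80.0 | 0.3 |
| beta | 120 | 0.6 |
| beta | 150 | 3.3 |
| theta | 4.00 | 56.7 |
| theta | 8.00 | 73.6 |
| theta | 10.0 | 72.2 |
| theta | 15.0 | 71.9 |
| theta | 20.0 | 71.4 |
| theta | 25.0 | 72.7 |
| delta | 30.0 | 0.6 |
| delta | 60.0 | 1.8 |
| delta | 80.0 | 0 |
| delta | 120 | 2.1 |
| delta | 150 | 5.1 |

(standard deviation of a reading: 0.5 percentage points)

- ranking by amount of product, in percent of the starting material charged, from high to low, at 25 d (violet / ochre / amber / grey / blue)
- the amount of product, in percent of the starting material charged of the flask you put first, at 25 d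
- the amount of product, in percent of the starting material charged of the flask you put last, at 25 d

I keep a ledger of the starting material, opened with the whole charge. The theta run shows a debit: from 8.00 d on, its readings average 72.4% and stay flat up to 25.0 d. I take it that the protic impurity destroys starting material mole for mole, and since its charge in theta is smaller than that of the starting material, that loss can go no further than the impurity charged, which makes the protic impurity the limiting reagent of this entry. For the new flasks I call 20.0% the impurity debit: the protic impurity charged per starting material charged. The ledger closes when the starting material is gone, and product is then the charge minus the debit times the share of impurity actually spent.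

Theta has a debit of 30.0%, so full payment gives 70.0%. The readings stand 2.4 percentage points higher, against a scatter of 0.5 points on each reading, so I read 7.87% of theta's debit as unpaid.

Now the speed. Theta was flat by 8.00 d at 55 °C, and 25 d is longer, so I count violet at 50 °C, a little cooler than theta, and the hotter grey and amber as closed. They should stand at 80.0% or somewhat above, and theta's unpaid share gives 81.6%. One end state shows no trend with temperature, so it is my own bet that the unpaid share grows with heat, which puts amber first, then grey, then violet. Blue, at 20 °C, lies close to the 15 °C runs, where beta reads 0% at 25.0 d, so I expect it last and near zero, with ochre short of the ledger's close.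

The forecast gives violet > grey > amber > ochre > blue, with 81% (76% to 85%) for the first flask and 0.2% (0% to 1.5%) for the last, and parts from my bet on the hot flasks: “Their order is essentially a tie, so I put the coolest first in case of slight degradation.”

The flasks give amber > grey > violet > ochre > blue, with amber at 89.0% and blue at 0.182%. At 25.0 d amber holds 0% starting material and still 45% of its own protic impurity. In the ledger, the debit of 20.0% is therefore paid on 55.0% of the impurity, so the entry for quenched substrate is 11.0% and the closing balance of product is 89.0%.

    starting material + product → 2 product (k = 4.69 × 10⁻⁴ L mol⁻¹ s⁻¹, Ea = 88.0 kJ mol⁻¹)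
    starting material → product (k = 4.60 × 10⁻⁸ s⁻¹, Ea = 116 kJ mol⁻¹)
    starting material + protic impurity → quenched substrate (k = 2.72 × 10⁻⁴ L mol⁻¹ s⁻¹, Ea = 59.0 kJ mol⁻¹)
    (constants at 50 °C)

Blue's charge run at 45 °C holds 0% starting material at 25.0 d and keeps 2.0% of its impurity, so the ledger closes at 80.4%. The computed product in that flask is 80.4%.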